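**Retrosynthetic overview**

- Numbering: ring A is C1 (CMe2), C2, C3 (CHBr), C4, C5 (C(Me)OH), C6 (spiro); ring B is C6, C7=C8, C9 (=CHBr), C10, C11. The route rests on one feature: in a ring A cyclohexenyl divinyl ketone, C6=C7–C8=C9(O)–C10=C11 is a hexatriene that lacks only the C6–C11 bond.
- Late disconnections: C3–Br (SN2 on the C3 alcohol with inversion), C5–OH (hydroxyl-directed epoxide of C4=C5, hydride at C4), C9=CHBr (Wittig on the ring B enone).
- Key disconnection C6–C11: 6π-electrocyclisation of the trienolate obtained by vinylogous enolisation (loss of H from C4) of the dienone. Both C8=C9 geometries arise on enolisation, so the closure is run on the potassium trienolate, in which they can interconvert.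
- The dienone comes from the ring A enol triflate by Heck coupling with N-methoxy-N-methylacrylamide and vinyl Grignard addition; ring A is ketoisophorone, its one stereocentre set by two reductions.
- Ring order: ring A is present from the start; ring B and the spiro centre C6 are formed in the key step.

Key step: step 7

Assumption: an ene-reductase of the old yellow enzyme family with a glucose dehydrogenase recycling system, and N-methoxy-N-methylacrylamide, are taken as purchasable. Atom numbers C1–C11 are those of the overview; compounds 1–4 carry ordinary cyclohexanone locants in their names.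

**Route**

Step 1
Reactants: 1 ketoisophorone (2,6,6-trimethylcyclohex-2-ene-1,4-dione)
Product: 2 (6R)-levodione [(R)-2,2,6-trimethylcyclohexane-1,4-dione]
Conditions: ene-reductase (old yellow enzyme), NADP+ (cat.), glucose dehydrogenase, D-glucose, phosphate buffer pH 6.5, 30 °C
Reagents that add atoms: none
Why: Enzymatic asymmetric conjugate reduction of the ene-dione C=C by a flavin ene-reductase should set the methyl-bearing carbon as R, the usual sense for this substrate, and near-neutral pH with prompt extraction limits racemisation of this α-stereocentre.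

Step 2
Reactants: 2 (6R)-levodione
Product: 3 (4R,6R)-4-hydroxy-2,2,6-trimethylcyclohexan-1-one (trans-actinol)
Conditions: LiBH(sBu)3 (L-Selectride), THF, −78 °C
Reagents that add atoms: none
Why: Substrate-controlled hydride reduction: the C4 carbonyl is far more accessible than C1 (flanked by CMe2 and CHMe), and the axial C2 methyl blocks axial approach, so the bulky borohydride should attack equatorially and give the axial alcohol trans to the C6 methyl.

Step 3
Reactants: 3 (4R,6R)-4-hydroxy-2,2,6-trimethylcyclohexan-1-one
Product: 4 (4R,6R)-4-[(tert-butyldimethylsilyl)oxy]-2,2,6-trimethylcyclohexan-1-one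
Conditions: TBSCl, imidazole, DMF, 23 °C
Reagents that add atoms: tert-butyldimethylsilyl chloride, CC(C)(C)[Si](C)(C)Cl
Why: Standard imidazole-promoted silylation of a secondary alcohol, which masks the hydroxyl for the enolate and organometallic steps that follow.

Step 4
Reactants: 4 (4R,6R)-4-[(tert-butyldimethylsilyl)oxy]-2,2,6-trimethylcyclohexan-1-one
Product: 5 (R)-4-[(tert-butyldimethylsilyl)oxy]-2,6,6-trimethylcyclohex-1-en-1-yl trifluoromethanesulfonate
Conditions: LiN(iPr)2, THF, −78 → 0 °C; PhNTf2, 0 → 23 °C
Reagents that add atoms: N-phenylbis(trifluoromethanesulfonimide), FC(F)(F)S(=O)(=O)N(c1ccccc1)S(=O)(=O)C(F)(F)F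
Why: Enolate O-triflation: the ketone can enolise only toward the methyl-bearing α-carbon (the other is quaternary), so the tetrasubstituted enol triflate forms regiospecifically, erasing the methyl stereocentre and leaving the silyloxy carbon (C3 of the route numbering) untouched.

Step 5
Reactants: 5 (R)-enol triflate; 6 N-methoxy-N-methylacrylamide
Product: 7 (R,E)-3-{4-[(tert-butyldimethylsilyl)oxy]-2,6,6-trimethylcyclohex-1-en-1-yl}-N-methoxy-N-methylprop-2-enamide
Conditions: Pd(OAc)2 (cat.), PPh3, Et3N, DMF, 70 °C
Reagents that add atoms: none
Why: Heck reaction of an enol triflate with an acrylamide, in which syn insertion and syn β-hydride elimination should give the E-dienamide (the C6–C7 bond and the C7=C8 alkene).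

Step 6
Reactants: 7 Weinreb dienamide; 8 vinylmagnesium bromide
Product: 9 (R,E)-1-{4-[(tert-butyldimethylsilyl)oxy]-2,6,6-trimethylcyclohex-1-en-1-yl}penta-1,4-dien-3-one
Conditions: THF, −20 → 0 °C; poured into cold 1 M HCl
Reagents that add atoms: none
Why: Weinreb ketone synthesis: the chelated tetrahedral intermediate stops at mono-addition, and the inverse acidic quench protonates the released N,O-dimethylhydroxylamine before it can add to the new vinyl ketone.

Step 7
Reactants: 9 cross-conjugated dienone
Product: 13 (3S,6S)-3-[(tert-butyldimethylsilyl)oxy]-1,1,5-trimethylspiro[5.5]undeca-4,7-dien-9-one, via trimethylsilyl tetraenol ether 10 (not isolated), via potassium trienolate 11 (not isolated), via potassium spiro dienolate 12 (not isolated)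
Conditions: TMSOTf, iPr2NEt, CH2Cl2, −78 → 0 °C; pentane, filter, concentrate; KOtBu, 18-crown-6, THF, −78 → 0 °C; AcOH, −78 °C
Reagents that add atoms: none
Why: Proposed new method: TMSOTf and iPr2NEt enolise the dienone vinylogously by loss of the axial C4 hydrogen (there is no α-hydrogen, and the endocyclic C4=C5 dienol derivative is the usual outcome for this ring type) to the tetraenol ether 10, and KOtBu cleaves its Si–O bond to the potassium trienolate 11, a 3-oxidohexatriene C6=C7–C8=C9(O−)–C10=C11. Because the negative charge is shared by O, C8, C6 and C4, the C8–C9 bond has reduced double-bond character, so the two C8=C9 geometries formed on enolisation should interconvert and drain through the s-cis,Z,s-cis rotamer, which undergoes thermal disrotatory 6π-electrocyclisation with bond formation between C6 and C11 to the cyclohexadienolate 12, and protonation at C10 gives the C7=C8–C9 enone. The closest known reaction types are the oxyanion-accelerated 6π closure of 3-oxidohexatrienes (trienolates from alkenyllithium addition to cyclobutenones) to cyclohexadienolates below room temperature and thermal triene closures that create quaternary ring carbons, whereas a trienolate made by remote enolisation and closing to a spiro carbon flanked by two fully substituted carbons has no direct precedent. Ring B (six-membered) is closed by this single 6π disrotatory event. The new stereocentre C6 is controlled by ring A: the C3 silyloxy group must be equatorial (axial, it would meet the axial C1 methyl), which fixes the half-chair so that the axial C1 methyl covers one face of C6, and C11 should therefore bond to the other face, cis to the C3 oxygen. The step needs periselectivity over other closures of the tetraene and chemoselectivity over loss of the C3 oxygen: ring A locks the C4=C5–C6=C7 unit s-trans, which excludes both the 8π closure (C4 to C11) and the alternative 6π closure (C4 to C9), while the equatorial C3–O bond lies near the nodal plane of the π system and the low temperature disfavours β-elimination of silanolate.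

Step 8
Reactants: 13 spiro dienone silyl ether
Product: 14 (3S,6S)-3-hydroxy-1,1,5-trimethylspiro[5.5]undeca-4,7-dien-9-one
Conditions: HF·pyridine, pyridine, THF, 0 → 23 °C
Reagents that add atoms: none
Why: Fluoride-mediated cleavage of the secondary silyl ether under buffered conditions, which should leave the enone and the allylic alcohol unchanged.

Step 9
Reactants: 14 allylic alcohol
Product: 15 (3S,4S,5R,6S)-4,5-epoxy-3-hydroxy-1,1,5-trimethylspiro[5.5]undec-7-en-9-one (epoxide oxygen cis to the C3 hydroxyl)
Conditions: mCPBA, NaHCO3, CH2Cl2, 0 °C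
Reagents that add atoms: 3-chloroperoxybenzoic acid, OOC(=O)c1cccc(Cl)c1
Why: Hydroxyl-directed (Henbest) peracid epoxidation: hydrogen bonding to the pseudoequatorial allylic C3–OH should deliver oxygen to the syn face of the electron-rich trisubstituted C4=C5 (the axial C1 methyl also shields the other face), setting C4 and C5, while the electron-poor enone alkene is not attacked and the buffer prevents acid-induced rearrangement.

Step 10
Reactants: 15 epoxy alcohol enone
Product: 16 (3S,4S,5R,6S,9Z)-9-(bromomethylidene)-4,5-epoxy-1,1,5-trimethylspiro[5.5]undec-7-en-3-ol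
Conditions: [Ph3PCH2Br]Br, KOtBu, THF, −78 °C; add 15; −78 → 0 °C
Reagents that add atoms: (bromomethyl)triphenylphosphonium bromide, BrC[P+](c1ccccc1)(c1ccccc1)c1ccccc1.[Br-]
Why: Wittig bromomethylenation of the enone carbonyl by 1,2-addition of the ylide (used in excess to cover the free hydroxyl); bromine is expected to be placed syn to the flat C8–H flank, because the C10 methylene presents an axial hydrogen on the face of attack, to give the Z isomer, any E isomer being removed by chromatography.

Step 11
Reactants: 16 epoxy alcohol bromodiene
Product: 17 (3S,5S,6S,9Z)-9-(bromomethylidene)-1,1,5-trimethylspiro[5.5]undec-7-ene-3,5-diol (hydroxyls cis)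
Conditions: LiEt3BH, THF, 0 → 40 °C
Reagents that add atoms: none
Why: SN2 epoxide opening by a trialkylborohydride: C5 is tertiary and neopentyl, so hydride should enter at the secondary C4 anti to the epoxide oxygen, leaving the C5–O bond and its configuration intact and giving the tertiary alcohol cis to the C3 hydroxyl, while the alkenyl bromide and the diene are inert to this reagent.

Step 12
Reactants: 17 cis-1,3-diol
Product: 18 (3R,5S,6S,9Z)-3-bromo-9-(bromomethylidene)-1,1,5-trimethylspiro[5.5]undec-7-en-5-ol (target)
Conditions: CBr4, PPh3, CH2Cl2, 0 → 23 °C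
Reagents that add atoms: carbon tetrabromide, BrC(Br)(Br)Br
Why: Appel bromination: the alkoxyphosphonium of the secondary C3 alcohol is displaced by bromide in an SN2 reaction with inversion (3S to 3R), expected to pass through the ring-flipped chair with an axial leaving group and equatorial entry of bromide, while the hindered tertiary hydroxyl is not activated.

**Compound list**

1 | ketoisophorone (2,6,6-trimethylcyclohex-2-ene-1,4-dione) | CC1=CC(=O)CC(C)(C)C1=O | starting material
2 | (6R)-levodione, (R)-2,2,6-trimethylcyclohexane-1,4-dione | C[C@@H]1CC(=O)CC(C)(C)C1=O | intermediate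
3 | (4R,6R)-4-hydroxy-2,2,6-trimethylcyclohexan-1-one | C[C@@H]1C[C@@H](O)CC(C)(C)C1=O | intermediate
4 | (4R,6R)-4-[(tert-butyldimethylsilyl)oxy]-2,2,6-trimethylcyclohexan-1-one | C[C@@H]1C[C@@H](O[Si](C)(C)C(C)(C)C)CC(C)(C)C1=O | intermediate
5 | (R)-4-[(tert-butyldimethylsilyl)oxy]-2,6,6-trimethylcyclohex-1-en-1-yl trifluoromethanesulfonate | CC1=C(OS(=O)(=O)C(F)(F)F)C(C)(C)C[C@H](O[Si](C)(C)C(C)(C)C)C1 | intermediate
6 | N-methoxy-N-methylacrylamide | C=CC(=O)N(C)OC | starting material
7 | (R,E)-3-{4-[(tert-butyldimethylsilyl)oxy]-2,6,6-trimethylcyclohex-1-en-1-yl}-N-methoxy-N-methylprop-2-enamide | CC1=C(/C=C/C(=O)N(C)OC)C(C)(C)C[C@H](O[Si](C)(C)C(C)(C)C)C1 | intermediate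
8 | vinylmagnesium bromide | C=C[Mg]Br | starting material
9 | (R,E)-1-{4-[(tert-butyldimethylsilyl)oxy]-2,6,6-trimethylcyclohex-1-en-1-yl}penta-1,4-dien-3-one (key-step precursor) | CC1=C(/C=C/C(=O)C=C)C(C)(C)C[C@H](O[Si](C)(C)C(C)(C)C)C1 | intermediate
10 | trimethylsilyl tetraenol ether: ring A with C4=C5 and exocyclic C6=C7, chain C7H–C8H=C9(OSiMe3)–C10H=C11H2, C3 silyl ether retained (3S); mixture of C6=C7 and C8=C9 geometries | CC1(C)C[C@H](O[Si](C)(C)C(C)(C)C)C=C(C)C1=CC=C(O[Si](C)(C)C)C=C | intermediate
11 | potassium trienolate corresponding to 10 (interconverting geometries) | CC1(C)C[C@H](O[Si](C)(C)C(C)(C)C)C=C(C)C1=CC=C([O-])C=C.[K+] | intermediate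
12 | potassium (3S,6S)-spiro dienolate: ring B closed, C7=C8–C9(O−)=C10 | CC1(C)C[C@H](O[Si](C)(C)C(C)(C)C)C=C(C)[C@@]12C=CC([O-])=CC2.[K+] | intermediate
13 | (3S,6S)-3-[(tert-butyldimethylsilyl)oxy]-1,1,5-trimethylspiro[5.5]undeca-4,7-dien-9-one (key-step product; C11 cis to the C3 oxygen) | CC1(C)C[C@H](O[Si](C)(C)C(C)(C)C)C=C(C)[C@@]12C=CC(=O)CC2 | intermediate
14 | (3S,6S)-3-hydroxy-1,1,5-trimethylspiro[5.5]undeca-4,7-dien-9-one | CC1(C)C[C@H](O)C=C(C)[C@@]12C=CC(=O)CC2 | intermediate
15 | (3S,4S,5R,6S)-4,5-epoxy-3-hydroxy-1,1,5-trimethylspiro[5.5]undec-7-en-9-one | CC1(C)C[C@H](O)[C@@H]2O[C@]2(C)[C@@]13C=CC(=O)CC3 | intermediate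
16 | (3S,4S,5R,6S,9Z)-9-(bromomethylidene)-4,5-epoxy-1,1,5-trimethylspiro[5.5]undec-7-en-3-ol (Br syn to C8) | CC1(C)C[C@H](O)[C@@H]2O[C@]2(C)[C@@]13C=C/C(=C\Br)CC3 | intermediate
17 | (3S,5S,6S,9Z)-9-(bromomethylidene)-1,1,5-trimethylspiro[5.5]undec-7-ene-3,5-diol | CC1(C)C[C@H](O)C[C@](C)(O)[C@@]12C=C/C(=C\Br)CC2 | intermediate
18 | (3R,5S,6S,9Z)-3-bromo-9-(bromomethylidene)-1,1,5-trimethylspiro[5.5]undec-7-en-5-ol | CC1(C)C[C@@H](Br)C[C@](C)(O)[C@@]12C=C/C(=C\Br)CC2 | target

**Step count**

Total steps: 12. Longest linear sequence: 12 (steps 1–12; the coupling partners 6 and 8 are purchased).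

**Steps most likely to fail**

1. Step 7 (Proposed new method). Several processes could defeat it:
   - enolisation toward the C5 methyl instead of C4, which would open 8π and other 6π channels;
   - rotation about C8–C9 in the trienolate too slow for the whole population to reach the closable rotamer;
   - vinylogous β-elimination of the C3 oxygen from the trienolate, or cationic (Nazarov-type) closure during silylation;
   - closure on the wrong face of C6, or an unfavourable equilibrium for a closure that builds a crowded quaternary centre.

   Fallback (known chemistry, from 5, returning at 13): the triflate 5 is carbonylated (Pd(OAc)2, PPh3, CO, MeOH, Et3N, DMF) to methyl (R)-4-[(tert-butyldimethylsilyl)oxy]-2,6,6-trimethylcyclohex-1-ene-1-carboxylate F1. Deconjugative alkylation of its lithium dienolate (LiN(iPr)2, DMPU, THF, −78 °C) with 2-(2-iodoethyl)-2-methyl-1,3-dioxolane at C6, anti to the axial C1 methyl, gives the quaternary ketal ester F2. Reduction with iBu2AlH gives the neopentyl alcohol F3, and Dess–Martin oxidation gives the ketal aldehyde F4. Mild acid (PPTS, wet acetone) frees the keto aldehyde F5, and intramolecular aldol condensation (KOH, MeOH) of its methyl ketone onto the non-enolisable aldehyde closes ring B as the C7=C8–C9 enone 13.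

2. Step 10. Oxaphosphetane formation may discriminate poorly between the C8–H and C10H2 flanks of the carbonyl, so the bromomethylene geometry may come out unselective or reversed. Enolisation of the ketone by the basic ylide would also lower conversion.

   Fallback (from 15, returning at 16): boron-Wittig olefination of 15 with lithiated bis(pinacolato)borylmethane (CH2(Bpin)2, lithium 2,2,6,6-tetramethylpiperidide, THF, 0 °C) gives two separable alkenyl boronates, the isomer with boron syn to C8 F6 and the isomer with boron syn to C10 F7. Both are taken to the same bromide 16 by halodeboronation of matching stereochemical course: F6 with NBS (retention), F7 with Br2 then NaOMe (inversion).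

3. Step 12. Backside attack on the equatorial alkoxyphosphonium is blocked by the syn-axial methyls at C1 and C5, so displacement must pass through the flipped chair. E2 elimination toward C2 or C4, or a stalled cyclic phosphorane of the cis-1,3-diol, may compete with substitution.

   Fallback (from 17, returning at 18): activation and displacement are separated. Chemoselective sulfonylation of the secondary hydroxyl (Tf2O, pyridine, CH2Cl2, −40 °C) gives the C3 triflate F8, which is displaced with inversion by soluble bromide (Bu4NBr, toluene, −20 → 0 °C), a temperature at which elimination should be slower.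

**Further compounds**

F1 | step 7 | methyl (R)-4-[(tert-butyldimethylsilyl)oxy]-2,6,6-trimethylcyclohex-1-ene-1-carboxylate | CC1=C(C(=O)OC)C(C)(C)C[C@H](O[Si](C)(C)C(C)(C)C)C1
F2 | step 7 | methyl ester with C4=C5 and quaternary C6 carrying the 2-(2-methyl-1,3-dioxolan-2-yl)ethyl chain (C11 cis to the C3 oxygen) | CC1(C)C[C@H](O[Si](C)(C)C(C)(C)C)C=C(C)[C@@]1(CCC2(C)OCCO2)C(=O)OC
F3 | step 7 | primary alcohol from reduction of F2 | CC1(C)C[C@H](O[Si](C)(C)C(C)(C)C)C=C(C)[C@@]1(CCC2(C)OCCO2)CO
F4 | step 7 | ketal aldehyde from oxidation of F3 | CC1(C)C[C@H](O[Si](C)(C)C(C)(C)C)C=C(C)[C@@]1(CCC2(C)OCCO2)C=O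
F5 | step 7 | keto aldehyde (C6 carries CHO and the 3-oxobutyl chain) | CC1(C)C[C@H](O[Si](C)(C)C(C)(C)C)C=C(C)[C@@]1(CCC(C)=O)C=O
F6 | step 10 | alkenyl pinacol boronate of 15 with boron syn to C8 | CC1(C)C[C@H](O)[C@@H]2O[C@]2(C)[C@@]13C=C/C(=C\B4OC(C)(C)C(C)(C)O4)CC3
F7 | step 10 | alkenyl pinacol boronate of 15 with boron syn to C10 | CC1(C)C[C@H](O)[C@@H]2O[C@]2(C)[C@@]13C=C/C(=C/B4OC(C)(C)C(C)(C)O4)CC3
F8 | step 12 | C3 trifluoromethanesulfonate of diol 17 | CC1(C)C[C@H](OS(=O)(=O)C(F)(F)F)C[C@](C)(O)[C@@]12C=C/C(=C\Br)CC2
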